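## Retrosynthetic overview

1. Last disconnection (ring expansion, 5→6). The 2H‑pyran ring O1–C2(Me)2–C3=C4–C4a–C8a is taken back to a 2‑isopropenyl‑2,3‑dihydrofuran ring O1–C3–C4–C4a–C8a, in which C2 is still exocyclic. A Pd(0)‑catalysed retro‑hydroaryloxylation/hydroaryloxylation moves O1 from C3 to C2.
2. Enabling feature. O1 sits on C8a, ortho to the C8 acyl group, so its phenoxide is a vinylogous carboxylate and a leaving group for Pd(0). C2 is a fully substituted allyl terminus, and C3=C4 ends in conjugation with the trioxygenated arene. C4a is flanked by O1 and the C5 methoxy group, so only O1 can close. The pyran ring has no stereocentre, so the centre of the five‑membered ring never needs control.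
3. Cyclohexene. An asymmetric Diels–Alder reaction of the dihydrobenzofuranyl 2'‑hydroxychalcone with (E)‑β‑ocimene on a chiral borate sets C1, C2 and C6 in one step.
4. Chalcone by Claisen–Schmidt condensation. Dihydrofuran by Heck/Tsuji–Trost heteroannulation of isoprene with the mono‑iodide of the symmetric 2',6'‑dihydroxy‑4'‑methoxyacetophenone.
5. Order of ring formation: arene (bought) → dihydrofuran → cyclohexene → pyran (from the dihydrofuran).

Key step: step 5

Assumption: (E)‑β‑ocimene is bought as the commercial E/Z mixture; the Z isomer cannot reach the s‑cis conformation and stays a spectator.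
Assumption: the VANOL borate is face‑selective, by analogy with related 2'‑hydroxychalcone cycloadditions; the sense of induction is to be established on the first run.

## Route

Step 1
Reactants: 1 2',6'-dihydroxy-4'-methoxyacetophenone
Product: 2 1-(2,6-dihydroxy-3-iodo-4-methoxyphenyl)ethan-1-one
Conditions: NIS (1.0 equiv), MeCN, 0 °C to rt, dark
Reagents that add atoms: N-iodosuccinimide (NIS), O=C1CCC(=O)N1I
Why: Electrophilic aromatic iodination; the two free ring positions of 1 are equivalent by symmetry and activated by three oxygen substituents, so one equivalent of NIS should give a single mono-iodide.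

Step 2
Reactants: 2 1-(2,6-dihydroxy-3-iodo-4-methoxyphenyl)ethan-1-one; 3 isoprene
Product: 4 rac-1-[6-hydroxy-4-methoxy-2-(prop-1-en-2-yl)-2,3-dihydro-1-benzofuran-7-yl]ethan-1-one
Conditions: Pd(OAc)2 (5 mol %), n-Bu4NCl, Na2CO3, isoprene (5 equiv), DMF, 80 °C, sealed tube
Reagents that add atoms: none
Why: Larock heteroannulation of a 1,3-diene (Heck insertion, then Tsuji–Trost closure); the aryl-Pd species adds to the unsubstituted vinyl terminus of isoprene and the neighbouring phenoxide closes 5-exo on the η3-allyl, which sets the single stereocentre without control (racemate), as intended.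

Step 3
Reactants: 4 rac-1-[6-hydroxy-4-methoxy-2-(prop-1-en-2-yl)-2,3-dihydro-1-benzofuran-7-yl]ethan-1-one; 5 benzaldehyde
Product: 6 rac-(E)-1-[6-hydroxy-4-methoxy-2-(prop-1-en-2-yl)-2,3-dihydro-1-benzofuran-7-yl]-3-phenylprop-2-en-1-one
Conditions: KOH (aq. 50 %), EtOH, 0 °C to rt; then dilute acid
Reagents that add atoms: none
Why: Claisen–Schmidt condensation; only the methyl ketone is enolisable, benzaldehyde has no α-hydrogen, the conjugated (E)-enone is the thermodynamic product and the allyl aryl ether is inert to hydroxide.

Step 4
Reactants: 6 rac-(E)-1-[6-hydroxy-4-methoxy-2-(prop-1-en-2-yl)-2,3-dihydro-1-benzofuran-7-yl]-3-phenylprop-2-en-1-one; 7 (E)-β-ocimene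
Product: 8 [6-hydroxy-4-methoxy-2-(prop-1-en-2-yl)-2,3-dihydro-1-benzofuran-7-yl][(1R,2S,6R)-3-methyl-2-(3-methylbut-2-en-1-yl)-6-phenylcyclohex-3-en-1-yl]methanone (both epimers at C2 of the dihydrofuran)
Conditions: VANOL (1.2 equiv, the enantiomer that delivers the 1R,2S,6R cyclohexene), B(OPh)3 (1.2 equiv), 5 Å MS, PhCF3, rt; then 6 and 7 (3 equiv), rt to 40 °C; aqueous work-up
Reagents that add atoms: none
Why: Chiral-borate-promoted asymmetric Diels–Alder reaction of a 2'-hydroxychalcone; binding of the phenol and carbonyl oxygens to boron lowers the LUMO, the 1-alkyl group of the diene directs "ortho" bonding, the (E)-enone fixes C1/C6 trans, the endo aroyl group places C1/C2 cis, the VANOL wall shields one enone face and so sets the absolute configuration, and the remote dihydrofuran centre stays unselected.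

Step 5
Reactants: 8 [6-hydroxy-4-methoxy-2-(prop-1-en-2-yl)-2,3-dihydro-1-benzofuran-7-yl][(1R,2S,6R)-3-methyl-2-(3-methylbut-2-en-1-yl)-6-phenylcyclohex-3-en-1-yl]methanone (both epimers)
Product: 10 (7-hydroxy-5-methoxy-2,2-dimethyl-2H-chromen-8-yl)[(1R,2S,6R)-3-methyl-2-(3-methylbut-2-en-1-yl)-6-phenylcyclohex-3-en-1-yl]methanone, via ring-opened dienylphenol 9 (not isolated)
Conditions: Pd2(dba)3 (2.5 mol %), DPEphos (6 mol %), toluene (0.02 M), 90 °C, argon
Reagents that add atoms: none
Why: Proposed new method: Pd(0) ionises the allylic C–O bond of the five-membered ring (O1 leaves as the phenoxide of a 2-acylphenol), β-hydride elimination from the benzylic CH2 of the η3-(2-methylallyl)palladium gives the (E)-1-aryl-3-methylbutadiene 9 and a Pd–H, the Pd–H re-adds to the terminal CH2 to give the η3-(1-aryl-3,3-dimethylallyl)palladium, which equilibrates syn/anti by π–σ–π, and O1 attacks the CMe2 terminus. The closest known reaction types are the Pd(0)-catalysed reversible addition of phenols across 1,3-dienes, the Pd(0)-catalysed elimination of allyl aryl ethers to 1,3-dienes and the 6-endo-trig Tsuji–Trost etherification that gives 2H-chromenes; new is their combination into a one-atom ring expansion. The pyran ring closes 6-endo-trig on the anti-η3-allyl (attack at the benzylic terminus would need a four-membered ring and the C5 methoxy group cannot close), so C2 moves from outside the ring to inside and the ring grows from five to six atoms. No stereocentre is formed: the uncontrolled centre of the dihydrofuran becomes the sp2 carbon C3, so both epimers of 8 funnel into one compound, while C1, C2 and C6 of the cyclohexene are not touched under these neutral conditions. All C–O bond-forming events are reversible, so the product is selected by thermodynamics, and the chromene has the unstrained ring, the tertiary ether carbon and a C3=C4 bond conjugated with the electron-rich arene. Chemoselectivity rests on 8 having only one allylic leaving group and on its two other C=C bonds being trisubstituted and poor partners for Pd–H.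

## Compound list

1 | 2',6'-dihydroxy-4'-methoxyacetophenone | CC(=O)c1c(O)cc(OC)cc1O | starting material
2 | 1-(2,6-dihydroxy-3-iodo-4-methoxyphenyl)ethan-1-one | CC(=O)c1c(O)cc(OC)c(I)c1O | intermediate
3 | isoprene | C=CC(C)=C | starting material
4 | rac-1-[6-hydroxy-4-methoxy-2-(prop-1-en-2-yl)-2,3-dihydro-1-benzofuran-7-yl]ethan-1-one | CC(=O)c1c(O)cc(OC)c2c1OC(C(C)=C)C2 | intermediate
5 | benzaldehyde | O=Cc1ccccc1 | starting material
6 | rac-(E)-1-[6-hydroxy-4-methoxy-2-(prop-1-en-2-yl)-2,3-dihydro-1-benzofuran-7-yl]-3-phenylprop-2-en-1-one | O=C(/C=C/c1ccccc1)c1c(O)cc(OC)c2c1OC(C(C)=C)C2 | intermediate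
7 | (E)-β-ocimene, (3E)-3,7-dimethylocta-1,3,6-triene | C=C/C(C)=C/CC=C(C)C | starting material
8 | Diels–Alder adduct, (1R,2S,6R)-cyclohexene, both epimers at the dihydrofuran C2 | COc1cc(O)c(C(=O)[C@@H]2[C@H](CC=C(C)C)C(C)=CC[C@H]2c2ccccc2)c2c1CC(C(C)=C)O2 | intermediate
9 | {2,6-dihydroxy-4-methoxy-3-[(1E)-3-methylbuta-1,3-dien-1-yl]phenyl}[(1R,2S,6R)-3-methyl-2-(3-methylbut-2-en-1-yl)-6-phenylcyclohex-3-en-1-yl]methanone (not isolated) | COc1cc(O)c(C(=O)[C@@H]2[C@H](CC=C(C)C)C(C)=CC[C@H]2c2ccccc2)c(O)c1/C=C/C(C)=C | intermediate
10 | (7-hydroxy-5-methoxy-2,2-dimethyl-2H-chromen-8-yl)[(1R,2S,6R)-3-methyl-2-(3-methylbut-2-en-1-yl)-6-phenylcyclohex-3-en-1-yl]methanone | COc1cc(O)c(C(=O)[C@@H]2[C@H](CC=C(C)C)C(C)=CC[C@H]2c2ccccc2)c2c1C=CC(C)(C)O2 | target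

Total step count: 5. Longest linear sequence: 5 steps (1 → 2 → 4 → 6 → 8 → 10).

## Steps most likely to fail

**Step 5 (Proposed new method).**
- Risk: Pd–H may move the isopropenyl double bond into the five-membered ring. Aromatisation of the furan would then be irreversible and would drain the equilibrium. The reaction may also stall at the ring-opened stage, with oligomerisation of the diene.
- Fallback: the ring enlargement is moved to the ketone stage, where acid is tolerated, and split into two known reactions. It sets out from 4.
  - Pd(OAc)2/PPh3-catalysed 1,4-elimination of the allyl aryl ether (Et3N, dioxane, reflux) gives the dienylphenol ketone F1.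
  - Catalytic PPTS in toluene closes it through the 1-aryl-3,3-dimethylallyl cation to the chromene ketone F2.
  - Claisen–Schmidt condensation with 5 gives the chromenochalcone F3.
  - The borate-promoted Diels–Alder reaction of step 4 with 7 comes back to the route at 10.

**Step 4.**
- Risk: facial or endo/exo selectivity may be poor if the ortho ring oxygen twists the boron-bound enone. Slow cycloaddition may also let the diene degrade.
- Fallback: asymmetric induction is given up in favour of a racemic synthesis with resolution. It sets out from 6 and 7.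
  - An electron-transfer Diels–Alder reaction on silica-supported silver nanoparticles (CH2Cl2, 50 °C) gives 8 together with its cyclohexene antipodes F4.
  - Step 5 on this mixture gives 10 together with its enantiomer F5.
  - Preparative chromatography on a chiral stationary phase removes F5, and the route is rejoined at 10.

**Step 2.**
- Risk: the very electron-rich aryl iodide may lose iodine by protodehalogenation. Insertion may also occur at the methyl-substituted terminus of isoprene.
- Fallback: the C–C bond is made first by alkylation and the ring is closed oxidatively. It sets out from 1.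
  - C-prenylation with prenyl bromide in aqueous KOH gives the 3'-prenyl ketone F6.
  - A Wacker-type oxidative cyclisation (Pd(OAc)2 cat., Cu(OAc)2 cat., O2, MeOH/H2O) proceeds by 5-exo oxypalladation and β-hydride elimination towards a methyl group. It comes back to the route at 4.

## Further compounds

F1 | step 5 | 1-{2,6-dihydroxy-4-methoxy-3-[(1E)-3-methylbuta-1,3-dien-1-yl]phenyl}ethan-1-one | CC(=O)c1c(O)cc(OC)c(/C=C/C(C)=C)c1O
F2 | step 5 | 1-(7-hydroxy-5-methoxy-2,2-dimethyl-2H-chromen-8-yl)ethan-1-one | CC(=O)c1c(O)cc(OC)c2c1OC(C)(C)C=C2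
F3 | step 5 | (E)-1-(7-hydroxy-5-methoxy-2,2-dimethyl-2H-chromen-8-yl)-3-phenylprop-2-en-1-one | O=C(/C=C/c1ccccc1)c1c(O)cc(OC)c2c1OC(C)(C)C=C2
F4 | step 4 | (1S,2R,6S)-cyclohexene antipodes of 8, both epimers at the dihydrofuran C2 | COc1cc(O)c(C(=O)[C@H]2[C@@H](CC=C(C)C)C(C)=CC[C@@H]2c2ccccc2)c2c1CC(C(C)=C)O2
F5 | step 4 | enantiomer of 10, (1S,2R,6S) | COc1cc(O)c(C(=O)[C@H]2[C@@H](CC=C(C)C)C(C)=CC[C@@H]2c2ccccc2)c2c1C=CC(C)(C)O2
F6 | step 2 | 1-[2,6-dihydroxy-4-methoxy-3-(3-methylbut-2-en-1-yl)phenyl]ethan-1-one | CC(=O)c1c(O)cc(OC)c(CC=C(C)C)c1O
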